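**Assumptions (one line each):** Dihydro‑β‑ionone, [2‑(1,3‑dioxolan‑2‑yl)ethyl]triphenylphosphonium bromide and (Z)‑crotyl‑Bpin are taken as commercial. The C5=C6 alkene (3, 4, 6–8) is an E/Z mixture, which does not matter because it is consumed in Step 6 through a planar cation.

## Retrosynthetic overview
1. The target's side chain and methyl ester are unmasked at the end by ozonolysis. The tetrasubstituted alkene of the 2,6,6‑trimethylcyclohexene ring becomes MeCO(CH2)3CMe2CO–, and the terminal vinyl group becomes CO2Me.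
2. The only new ring is the 1,2‑dioxane. It comes from a secondary hydroperoxide adding to a trisubstituted alkene (6‑endo, Markovnikov); C6 is set relative to C3 in this step.
3. The hydroperoxide comes from a syn homoallylic alcohol by SN2 inversion with H2O2. That alcohol, with its adjacent Me‑bearing carbon, comes from organocatalytic (Z)‑crotylboration of an aldehyde.
4. The aldehyde comes from dihydro‑β‑ionone by Wittig olefination with a dioxolane ylide, then hydrolysis.

## Route

**Step 1**
Reactants: 1 dihydro‑β‑ionone; 2 [2‑(1,3‑dioxolan‑2‑yl)ethyl]triphenylphosphonium bromide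
Product: 3 acetal‑alkene (E/Z)
Conditions: KOtBu, THF, 0 → 50 °C
Reagents that add atoms: none
Why: Wittig olefination of the methyl ketone builds the C5=C6 trisubstituted alkene and the C3–C5 arm with C3 masked as an acetal; no stereocentre is formed.

**Step 2**
Reactants: 3
Product: 4 β,γ‑unsaturated aldehyde
Conditions: PPTS (0.2 equiv), acetone/H2O 10:1, 50 °C; used crude
Reagents that add atoms: water (O)
Why: Mild acid hydrolysis of the dioxolane unmasks C3 as an aldehyde while leaving both alkenes intact.

**Step 3**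
Reactants: 4; 5 (Z)‑crotyl pinacolboronate
Product: 6 syn homoallylic alcohol, (3R,4R)
Conditions: (S)‑TRIP (10 mol %), toluene, 4 Å MS, −30 °C, 48 h; then aq. work‑up
Reagents that add atoms: none
Why: Chiral‑phosphoric‑acid‑catalysed allylboration goes through a Zimmerman–Traxler chair, so the Z‑crotyl reagent gives the syn relationship and the catalyst's chiral pocket sets the enantioface. This creates both C3 (carbinol) and Cα (Me‑bearing) stereocentres as the first stereocentres in the route.

**Step 4**
Reactants: 6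
Product: 7 mesylate, (3R,4R)
Conditions: MsCl, Et3N, CH2Cl2, 0 °C, 1 h
Reagents that add atoms: methanesulfonyl chloride, CS(=O)(=O)Cl
Why: Activation of the secondary alcohol as a sulfonate with retention of configuration.

**Step 5**
Reactants: 7
Product: 8 hydroperoxide, (3R,4S)
Conditions: 50 % aq. H2O2 (20 equiv), K2CO3 (2 equiv), THF/MeOH 1:1, 0 → 25 °C, 24 h
Reagents that add atoms: hydrogen peroxide, OO
Why: SN2 displacement by the α‑effect nucleophile HOO⁻ inverts C3, converting the syn alcohol series into the anti O–C3–Cα–Me relationship required by the target. The mild base favours substitution over elimination.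

**Step 6**
Reactants: 8
Product: 9 (3S,6S)‑3‑[(2R)‑but‑3‑en‑2‑yl]‑6‑methyl‑6‑[2‑(2,6,6‑trimethylcyclohex‑1‑en‑1‑yl)ethyl]‑1,2‑dioxane
Conditions: chiral IDPi acid (5 mol %, enantiomer matched to C3; screen both), cyclohexane, 4 Å MS, 0 °C, 48 h
Reagents that add atoms: none
Why: Proposed new method: the confined chiral IDPi anion protonates the trisubstituted alkene at C5 (Markovnikov) to give an ion pair with the tertiary C6 cation, and the tethered secondary hydroperoxide, hydrogen‑bonded to the anion, closes 6‑endo through a chair‑like transition state with the C3 substituent equatorial. The catalyst selects the face that puts the aryl‑ethyl chain axial, giving the 3,6‑cis isomer required by the target; without a catalyst, Me and chain are nearly isoenergetic and the ratio would be about 1:1. The closest known reactions are IDPi‑catalysed intramolecular hydroalkoxylation of unactivated alkenes and acid‑mediated cyclisation of alkenyl hydroperoxides to 1,2‑dioxanes.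

**Step 7**
Reactants: 9
Product: 10 keto‑aldehyde
Conditions: O3, CH2Cl2, −78 °C; then Me2S (10 equiv), −78 → 25 °C
Reagents that add atoms: ozone, [O-][O+]=O
Why: Ozonolysis cleaves the ring alkene to the MeCO(CH2)3CMe2CO– side chain and the vinyl group to CHO; the dialkyl peroxide survives, and no stereocentre is touched.

**Step 8**
Reactants: 10
Product: 11 acid
Conditions: NaClO2, NaH2PO4, 2‑methyl‑2‑butene, tBuOH/H2O 3:1, 0 °C, 1 h
Reagents that add atoms: sodium chlorite, [Na+].[O-]Cl=O
Why: Pinnick oxidation is chemoselective for the aldehyde over the two ketones and leaves the peroxide and Cα configuration intact under its mild, buffered acidity.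

**Step 9**
Reactants: 11
Product: 12 target
Conditions: TMSCHN2, MeOH/toluene, 0 °C, 30 min
Reagents that add atoms: trimethylsilyldiazomethane, C[Si](C)(C)[CH-][N+]#N
Why: Neutral diazoalkane esterification converts the acid to the methyl ester without touching the ketones, peroxide or Cα stereocentre.

## Compound list
1 | dihydro‑β‑ionone, 4‑(2,6,6‑trimethylcyclohex‑1‑en‑1‑yl)butan‑2‑one | CC(=O)CCC1=C(C)CCCC1(C)C | starting material
2 | [2‑(1,3‑dioxolan‑2‑yl)ethyl]triphenylphosphonium bromide | [Br-].C1(CC[P+](c2ccccc2)(c2ccccc2)c2ccccc2)OCCO1 | starting material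
3 | 2‑[3‑methyl‑5‑(2,6,6‑trimethylcyclohex‑1‑en‑1‑yl)pent‑2‑en‑1‑yl]‑1,3‑dioxolane (E/Z) | CC1=C(CCC(C)=CCC2OCCO2)C(C)(C)CCC1 | intermediate
4 | 4‑methyl‑6‑(2,6,6‑trimethylcyclohex‑1‑en‑1‑yl)hex‑3‑enal (E/Z) | O=CCC=C(C)CCC1=C(C)CCCC1(C)C | intermediate
5 | (Z)‑crotyl pinacolboronate | C/C=C\CB1OC(C)(C)C(C)(C)O1 | starting material
6 | (3R,4R)‑3,7‑dimethyl‑9‑(2,6,6‑trimethylcyclohex‑1‑en‑1‑yl)nona‑1,6‑dien‑4‑ol | C=C[C@@H](C)[C@H](O)CC=C(C)CCC1=C(C)CCCC1(C)C | intermediate
7 | mesylate of 6, (3R,4R) | C=C[C@@H](C)[C@H](OS(C)(=O)=O)CC=C(C)CCC1=C(C)CCCC1(C)C | intermediate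
8 | (3R,4S)‑4‑hydroperoxy‑3,7‑dimethyl‑9‑(2,6,6‑trimethylcyclohex‑1‑en‑1‑yl)nona‑1,6‑diene | C=C[C@@H](C)[C@@H](OO)CC=C(C)CCC1=C(C)CCCC1(C)C | intermediate
9 | (3S,6S)‑3‑[(2R)‑but‑3‑en‑2‑yl]‑6‑methyl‑6‑[2‑(2,6,6‑trimethylcyclohexenyl)ethyl]‑1,2‑dioxane | C=C[C@@H](C)[C@@H]1CC[C@](C)(CCC2=C(C)CCCC2(C)C)OO1 | intermediate
10 | (2S)‑2‑[(3S,6R)‑6‑(4,4‑dimethyl‑3,8‑dioxononyl)‑6‑methyl‑1,2‑dioxan‑3‑yl]propanal | O=C[C@@H](C)[C@@H]1CC[C@](C)(CCC(=O)C(C)(C)CCCC(C)=O)OO1 | intermediate
11 | corresponding (2S)‑propanoic acid | OC(=O)[C@@H](C)[C@@H]1CC[C@](C)(CCC(=O)C(C)(C)CCCC(C)=O)OO1 | intermediate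
12 | Diacarperoxide B, methyl (2S)‑2‑[(3S,6R)‑6‑(4,4‑dimethyl‑3,8‑dioxononyl)‑6‑methyl‑1,2‑dioxan‑3‑yl]propanoate | COC(=O)[C@@H](C)[C@@H]1CC[C@](C)(CCC(=O)C(C)(C)CCCC(C)=O)OO1 | target

**Total steps:** 9. **Longest linear sequence:** 9 (1 → 3 → 4 → 6 → 7 → 8 → 9 → 10 → 11 → 12).

## Three steps most likely to fail
1. **Step 6 (proposed new cyclisation):** it may give poor 3,6‑cis selectivity or Hock cleavage of the hydroperoxide under the strong acid.
   Fallback: from mesylate 7, run Isayama–Mukaiyama hydroperoxidation of the C5=C6 alkene (Co(acac)2, O2, Et3SiH) to give the C6 tertiary hydroperoxide, then close the ring by base‑mediated intramolecular SN2 at C3 (inversion). Separate the C6 epimers by HPLC.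
2. **Step 5 (H2O2 SN2 on a β‑branched secondary mesylate):** elimination to a conjugated diene may compete.
   Fallback: make the C6 hydroperoxide from alcohol 6 by Mukaiyama hydroperoxidation and close the ring by intramolecular Mitsunobu (DIAD, PPh3), which also inverts C3 and skips the mesylate.
3. **Step 3 (catalytic Z‑crotylboration of an enolisable, isomerisation‑prone β,γ‑unsaturated aldehyde):** enantioselectivity or syn selectivity may be low.
   Fallback: stoichiometric Brown crotylation with (Z)‑crotyl‑diisopinocampheylborane of the appropriate Ipc chirality, which is reagent‑controlled and gives the syn (3R,4R) alcohol.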